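**Strategy.** The plan cuts ring C at two bonds, C3–O(sulfate) and O1–C2. C3 lies between the C4 carbonyl and the O1–C2 enol ether of the pyranone. With ring C opened and NMe2 placed on C2, C3 becomes the nucleophilic α-carbon of a push-pull enaminone. In one operation this carbon should lift an intact O–SO3 unit out of the peroxide bond of peroxydisulfate. The ortho hydroxyl of ring A then captures the iminium carbon, and dimethylamine departs. O3 is thus born sulfated and never competes with O5, O7 or O4'. The precursor is a 2'-hydroxy β-aryl β-(dimethylamino) enone with its three other phenols benzylated, assembled from an acetophenone and a benzamide acetal.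

Key step: step 7

Assumption: the target is drawn as the protonated hydrogen sulfate, so the sulfate is carried as its tetrabutylammonium salt and protonated only in the last step; the target has no stereocentre.

Step 1
Reactants: 1 2,4,6-trihydroxyacetophenone
Product: 2 2-hydroxy-4,6-bis(benzyloxy)acetophenone
Conditions: BnBr (2.05 equiv), K2CO3 (2.2 equiv), DMF, 60 °C; recrystallise
Reagents that add atoms: benzyl bromide, BrCc1ccccc1
Why: Williamson ether synthesis under weak base, in which the para hydroxyl and one ortho hydroxyl are alkylated while the last ortho hydroxyl is held by a strong hydrogen bond to the acetyl oxygen and stays free when the halide is limited to two equivalents, a selectivity well established for acylphloroglucinols.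

Step 2
Reactants: 3 4-hydroxybenzoic acid
Product: 4 4-(benzyloxy)benzoic acid
Conditions: BnBr (1.1 equiv), KOH (2.5 equiv), EtOH/H2O, reflux; then aq. HCl to pH 2, filter
Reagents that add atoms: benzyl bromide, BrCc1ccccc1
Why: Williamson ether synthesis on the dianion, whose phenoxide is far more nucleophilic than its carboxylate, with any benzyl ester saponified by the excess KOH in the same pot.

Step 3
Reactants: 4 4-(benzyloxy)benzoic acid
Product: 6 4-(benzyloxy)-N,N-dimethylbenzamide, via 4-(benzyloxy)benzoyl chloride 5 (not isolated)
Conditions: (COCl)2 (1.2 equiv), DMF (cat.), CH2Cl2, 0 °C to rt, evaporate; then Me2NH (40% aq., 1.5 equiv), K2CO3 (1.5 equiv), CH2Cl2/H2O, 0 °C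
Reagents that add atoms: oxalyl chloride, O=C(Cl)C(=O)Cl (chlorine of 5); dimethylamine, CNC
Why: Acid chloride formation under Vilsmeier-type catalysis followed by Schotten–Baumann amidation, both of which leave an aryl benzyl ether untouched.

Step 4
Reactants: 6 4-(benzyloxy)-N,N-dimethylbenzamide
Product: 8 4-(benzyloxy)-N,N-dimethylbenzamide dimethyl acetal, via O-methyl imidate tetrafluoroborate 7 (not isolated)
Conditions: Me3OBF4 (1.05 equiv), dry CH2Cl2, rt; concentrate; NaOMe (1.1 equiv), MeOH, −10 °C; evaporate, take up in dry toluene, filter under N2; use crude at once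
Reagents that add atoms: trimethyloxonium tetrafluoroborate, C[O+](C)C.F[B-](F)(F)F; sodium methoxide, C[O-].[Na+]
Why: O-alkylation of a tertiary amide with a Meerwein salt gives the alkoxyiminium salt, and methoxide adds to its carbon at low temperature, which is the standard preparation of amide acetals that lack α-hydrogens.

Step 5
Reactants: 2 2-hydroxy-4,6-bis(benzyloxy)acetophenone; 8 4-(benzyloxy)-N,N-dimethylbenzamide dimethyl acetal
Product: 9 (E)-1-[2-hydroxy-4,6-bis(benzyloxy)phenyl]-3-[4-(benzyloxy)phenyl]-3-(dimethylamino)prop-2-en-1-one
Conditions: 8 (1.5 equiv), dry toluene, 90 °C, slow N2 sweep to carry off MeOH, base-washed glassware; crystallise (EtOAc/heptane) or filter through basic alumina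
Reagents that add atoms: none
Why: Amide acetal condensation with an aryl methyl ketone (the aryl counterpart of the enaminone synthesis with DMF or dimethylacetamide dimethyl acetal), in which ionisation of 8 supplies methoxide to enolise the acetyl group and an alkoxyiminium ion for the enolate to attack, methanol removal drives the reaction, and the acid-free medium keeps the chelated phenol from closing the ring early.

Step 6
Reactants: 10 potassium peroxydisulfate, K2S2O8
Product: 11 bis(tetrabutylammonium) peroxydisulfate
Conditions: Bu4NHSO4 (2.0 equiv), H2O, rt, 30 min; extract CH2Cl2, dry (MgSO4), evaporate below 30 °C; store cold and dark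
Reagents that add atoms: tetrabutylammonium hydrogensulfate, CCCC[N+](CCCC)(CCCC)CCCC.OS(=O)(=O)[O-]
Why: Ion-pair metathesis, in which the lipophilic cation carries peroxydisulfate into CH2Cl2 while KHSO4 stays in water, a known route to this organic-soluble oxidant.

Step 7
Reactants: 9 (E)-1-[2-hydroxy-4,6-bis(benzyloxy)phenyl]-3-[4-(benzyloxy)phenyl]-3-(dimethylamino)prop-2-en-1-one; 11 bis(tetrabutylammonium) peroxydisulfate
Product: 14 tetrabutylammonium 5,7-bis(benzyloxy)-2-[4-(benzyloxy)phenyl]-4-oxo-4H-chromen-3-yl sulfate, via C3-sulfonatooxy iminium zwitterion 12 (not isolated), via 2-(dimethylamino)flavanone 3-sulfate 13 (not isolated)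
Conditions: 11 (1.2 equiv), activated 4 Å MS, dry degassed MeCN, 0 °C to 20 °C, dark, Ar, no added base, no transition metal salts; partition CH2Cl2/cold water; neutral silica, CH2Cl2/MeOH
Reagents that add atoms: none
Why: Proposed new method: the NMe2-activated α-carbon of 9 (future C3) should displace sulfate from one peroxide oxygen of S2O8(2−) in a two-electron attack on oxygen, giving zwitterion 12 in which the new C3–O bond already carries SO3−. The chelated hydroxyl of ring A then adds to the iminium carbon (6-exo-trig, new O1–C2 bond, closure of ring C) to give aminal 13, and the released sulfate/hydrogensulfate pair shuttles protons so that Me2NH leaves under push from O1 and the acidic C3–H is lost, which installs the C2=C3 bond of the 4-pyranone. The closest known reaction types are the Elbs and Boyland–Sims peroxydisulfate oxidations (among them 4-pyridone to its 3-sulfate, also a vinylogous amide α-carbon), the α-acyloxylation of enaminones with PhI(OAc)2, and the halogen- or chalcogen-triggered annulation of ortho-hydroxyaryl enaminones to 3-substituted chromones. The stereocentres at C2 and C3 of 12 and 13 are transient and vanish in the elimination, so none needs control, and the E geometry of 9 is likewise erased. The selectivity needed is oxygen transfer to C3 rather than to ring A para to its hydroxyl or hydrogen abstraction at the benzylic CH2 groups; it is secured because the phenol stays un-ionised and hydrogen-bonded, every other oxygen is an ether, and cold, dark, metal-free conditions keep the O–O bond from homolysing to sulfate radical anions. The by-products pair up as a mixed dimethylammonium tetrabutylammonium sulfate, so the medium stays near neutral and the acid-labile enol sulfate should survive.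

Step 8
Reactants: 14 tetrabutylammonium 5,7-bis(benzyloxy)-2-[4-(benzyloxy)phenyl]-4-oxo-4H-chromen-3-yl sulfate
Product: 15 tetrabutylammonium kaempferol 3-sulfate
Conditions: H2 (1 atm), 10% Pd/C (chloride-free grade), THF/MeOH 1:1, rt; filter through Celite, evaporate below 30 °C
Reagents that add atoms: none
Why: Heterogeneous hydrogenolysis of aryl benzyl ethers is neutral and forms only toluene, the aprotic Bu4N+ counter-ion keeps the sulfate a salt so that no amine additive (which would slow O-debenzylation on palladium) is needed, and the tetrasubstituted C2=C3 bond and the sulfate monoester anion are inert under these conditions.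

Step 9
Reactants: 15 tetrabutylammonium kaempferol 3-sulfate
Product: 16 kaempferol 3-O-sulfate (hydrogen sulfate form)
Conditions: Dowex 50WX8 (H+ form, prewashed), H2O/t-BuOH 4:1, 0–4 °C, short column, contact of a few minutes; freeze the eluate at once, lyophilise; store dry at −20 °C
Reagents that add atoms: none
Why: Cation exchange on a sulfonic acid resin, which binds the lipophilic Bu4N+ and releases H+, while low temperature, brief contact and immediate freeze-drying limit acid-catalysed cleavage of the enol sulfate.

**Compound list**
1 | 2,4,6-trihydroxyacetophenone | CC(=O)c1c(O)cc(O)cc1O | starting material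
2 | 2-hydroxy-4,6-bis(benzyloxy)acetophenone | CC(=O)c1c(O)cc(OCc2ccccc2)cc1OCc1ccccc1 | intermediate
3 | 4-hydroxybenzoic acid | O=C(O)c1ccc(O)cc1 | starting material
4 | 4-(benzyloxy)benzoic acid | O=C(O)c1ccc(OCc2ccccc2)cc1 | intermediate
5 | 4-(benzyloxy)benzoyl chloride | O=C(Cl)c1ccc(OCc2ccccc2)cc1 | intermediate
6 | 4-(benzyloxy)-N,N-dimethylbenzamide | CN(C)C(=O)c1ccc(OCc2ccccc2)cc1 | intermediate
7 | [4-(benzyloxy)phenyl](methoxy)methylidene-dimethylammonium tetrafluoroborate | COC(=[N+](C)C)c1ccc(OCc2ccccc2)cc1.F[B-](F)(F)F | intermediate
8 | 1-[4-(benzyloxy)phenyl]-1,1-dimethoxy-N,N-dimethylmethanamine (amide dimethyl acetal) | COC(OC)(N(C)C)c1ccc(OCc2ccccc2)cc1 | intermediate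
9 | (E)-1-[2-hydroxy-4,6-bis(benzyloxy)phenyl]-3-[4-(benzyloxy)phenyl]-3-(dimethylamino)prop-2-en-1-one | CN(C)/C(=C/C(=O)c1c(O)cc(OCc2ccccc2)cc1OCc1ccccc1)c1ccc(OCc2ccccc2)cc1 | intermediate
10 | potassium peroxydisulfate, K2S2O8 | [K+].[K+].[O-]S(=O)(=O)OOS(=O)(=O)[O-] | starting material
11 | bis(tetrabutylammonium) peroxydisulfate | CCCC[N+](CCCC)(CCCC)CCCC.CCCC[N+](CCCC)(CCCC)CCCC.[O-]S(=O)(=O)OOS(=O)(=O)[O-] | intermediate
12 | 1-[2-hydroxy-4,6-bis(benzyloxy)phenyl]-3-[4-(benzyloxy)phenyl]-3-(dimethyliminio)-1-oxopropan-2-yl sulfate, racemic zwitterion | C[N+](C)=C(c1ccc(OCc2ccccc2)cc1)C(OS(=O)(=O)[O-])C(=O)c1c(O)cc(OCc2ccccc2)cc1OCc1ccccc1 | intermediate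
13 | tetrabutylammonium 5,7-bis(benzyloxy)-2-[4-(benzyloxy)phenyl]-2-(dimethylamino)-4-oxochroman-3-yl sulfate, racemic diastereomer mixture | CN(C)C1(c2ccc(OCc3ccccc3)cc2)Oc2cc(OCc3ccccc3)cc(OCc3ccccc3)c2C(=O)C1OS(=O)(=O)[O-].CCCC[N+](CCCC)(CCCC)CCCC | intermediate
14 | tetrabutylammonium 5,7-bis(benzyloxy)-2-[4-(benzyloxy)phenyl]-4-oxo-4H-chromen-3-yl sulfate | O=c1c(OS(=O)(=O)[O-])c(-c2ccc(OCc3ccccc3)cc2)oc2cc(OCc3ccccc3)cc(OCc3ccccc3)c12.CCCC[N+](CCCC)(CCCC)CCCC | intermediate
15 | tetrabutylammonium kaempferol 3-sulfate | O=c1c(OS(=O)(=O)[O-])c(-c2ccc(O)cc2)oc2cc(O)cc(O)c12.CCCC[N+](CCCC)(CCCC)CCCC | intermediate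
16 | kaempferol 3-O-sulfate | O=c1c(OS(=O)(=O)O)c(-c2ccc(O)cc2)oc2cc(O)cc(O)c12 | target

**Total step count:** 9. **Longest linear sequence:** 7 (steps 2, 3, 4, 5, 7, 8, 9, from 3 to 16).

**Steps most likely to fail**

(a) Step 7.
- Risk: oxygen transfer to C3 may be too slow at temperatures where the peroxide bond stays intact. Single-electron oxidation of the electron-rich enaminone could start radical chains that attack the benzylic positions. Adventitious water could hydrolyse the iminium stage, and stray protons could close the ring without oxygenation.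
- Fallback (known chemistry), from 9 back to 14:
  - 9 is closed deliberately in warm acetic acid to 5,7,4'-tri-O-benzylapigenin F1, the usual acid cyclisation of ortho-hydroxyaryl enaminones.
  - Dimethyldioxirane in acetone/CH2Cl2 at 0 °C converts F1 into the flavone 2,3-epoxide F2.
  - A trace of TsOH isomerises F2 to 5,7,4'-tri-O-benzylkaempferol F3.
  - The only free hydroxyl of F3, O3, is esterified with Bu4NHSO4 and N,N'-dicyclohexylcarbodiimide in pyridine at 4 °C. This is an established carbodiimide sulfation of flavonols and gives the tetrabutylammonium salt 14 directly.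

(b) Step 5.
- Risk: condensation at the hindered, donor-stabilised acetal carbon may be sluggish. The acetal could transfer a methyl group to the phenol. Prolonged heating could cause loss of dimethylamine with premature ring closure.
- Fallback, from 2 and 7 back to 9, replacing the thermal condensation by a low-temperature anionic bond formation:
  - Salt 7 is precipitated with dry ether after the methylation of step 4.
  - 2 is converted with LiN(SiMe3)2 (2.2 equiv) in THF at −78 °C into its dilithium enolate-phenoxide F4.
  - F4 attacks the alkoxyiminium carbon of 7 through carbon to give the lithium phenoxide of the β-(dimethylamino)-β-methoxy ketone F5.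
  - On warming to 0 °C, F5 expels methoxide under nitrogen push and is deprotonated. A quench with aqueous NaHCO3 then gives 9. The basic medium favours the open enaminone, because phenoxide leaves more readily than dimethylamide.

(c) Step 9.
- Risk: acid-catalysed hydrolysis of the enol sulfate during contact with the resin, or self-catalysed cleavage as the strong acid form is concentrated.
- Fallback, from 15 back to 16, separating removal of the organic cation from protonation:
  - Methanolic potassium acetate (CH3CO2K) precipitates potassium kaempferol 3-sulfate F6, which is stable to storage and can be recrystallised.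
  - When the acid form is needed, F6 is dissolved in ice-cold 0.05 M HCl and captured on a C18 reversed-phase cartridge through its hydrophobic flavone core.
  - KCl is washed off with cold dilute HCl and then briefly with cold water.
  - The product is eluted with cold aqueous MeCN and freeze-dried at once to give 16. The residual acid is volatile.

**Further compounds**
F1 | step 7 | 5,7-bis(benzyloxy)-2-[4-(benzyloxy)phenyl]-4H-chromen-4-one | O=c1cc(-c2ccc(OCc3ccccc3)cc2)oc2cc(OCc3ccccc3)cc(OCc3ccccc3)c12
F2 | step 7 | racemic 5,7-bis(benzyloxy)-2-[4-(benzyloxy)phenyl]-2,3-epoxychroman-4-one | O=C1C2OC2(c2ccc(OCc3ccccc3)cc2)Oc2cc(OCc3ccccc3)cc(OCc3ccccc3)c12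
F3 | step 7 | 5,7-bis(benzyloxy)-2-[4-(benzyloxy)phenyl]-3-hydroxy-4H-chromen-4-one | O=c1c(O)c(-c2ccc(OCc3ccccc3)cc2)oc2cc(OCc3ccccc3)cc(OCc3ccccc3)c12
F4 | step 5 | dilithium enolate-phenoxide of 2-hydroxy-4,6-bis(benzyloxy)acetophenone | [Li+].[Li+].C=C([O-])c1c([O-])cc(OCc2ccccc2)cc1OCc1ccccc1
F5 | step 5 | lithium 3,5-bis(benzyloxy)-2-{3-[4-(benzyloxy)phenyl]-3-(dimethylamino)-3-methoxypropanoyl}phenolate, racemic | COC(CC(=O)c1c([O-])cc(OCc2ccccc2)cc1OCc1ccccc1)(N(C)C)c1ccc(OCc2ccccc2)cc1.[Li+]
F6 | step 9 | potassium kaempferol 3-sulfate | O=c1c(OS(=O)(=O)[O-])c(-c2ccc(O)cc2)oc2cc(O)cc(O)c12.[K+]
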